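**Retrosynthetic overview** (positions carry the azulene numbering of the target: C-1 carbinol, C-3a quaternary, C-4 angelate, C-5=C-6, C-8 benzoate, C-8a ring-fusion CH)
1. The isopropyl group is added last to a C-1 cyclopentanone; the five-membered ring comes from rhodium hydroacylation (C-1–C-2) of a 4-pentenal.
2. The seven-membered ring is cut at C-3a–C-4 and at C-5=C-6. This excises C-4/C-5 as acrolein and leaves an open-chain (Z)-allylboronate with a C-6 isopropenyl group; carbonyl allylboration and ring-closing metathesis rejoin them in one flask.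
3. Enabling feature: C-4 is a secondary allylic carbinol lying between the quaternary C-3a and the trisubstituted C-5=C-6 alkene of the seven-membered ring. A two-carbon enal can therefore be joined by allylation on one side and metathesis on the other, and the (Z)-C-3=C-3a alkene fixes O-4 syn to C-8a.
4. The open chain comes from the Sharpless epoxide of (E)-5-methylhexa-2,5-dien-1-ol, opened at C-2 by a (Z)-alkenyl copper reagent (C-8 from the epoxidation, C-8a by inversion).
5. Ring order: seven-membered carbocycle (step 11), then five-membered ring (step 15).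

Key step: step 11

**Route**

Step 1
Reactants: 1 prop-2-yn-1-ol; 2 3-chloro-2-methylprop-1-ene
Product: 3 5-methylhex-5-en-2-yn-1-ol
Conditions: CuI (10 mol %), NaI (10 mol %), K2CO3, DMF, rt
Reagents that add atoms: none
Why: Copper-mediated coupling of a terminal alkyne with an allylic chloride (alkynylcopper allylation) gives the skipped enyne without protecting the alcohol; no stereocentre is formed.

Step 2
Reactants: 3 5-methylhex-5-en-2-yn-1-ol
Product: 4 (2E)-5-methylhexa-2,5-dien-1-ol
Conditions: LiAlH4, THF, 0 °C to reflux; aqueous NaOH work-up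
Reagents that add atoms: none
Why: Hydroxyl-directed trans-hydroalumination of the propargylic alcohol should give only the (E)-allylic alcohol and leave the isolated 1,1-disubstituted alkene untouched.

Step 3
Reactants: 4 (2E)-5-methylhexa-2,5-dien-1-ol
Product: 5 (2S,3S)-epoxy alcohol
Conditions: Ti(OiPr)4 (10 mol %), L-(+)-diisopropyl tartrate (12 mol %), tBuOOH, 4 Å MS, CH2Cl2, −20 °C
Reagents that add atoms: tert-butyl hydroperoxide CC(C)(C)OO
Why: Sharpless asymmetric epoxidation acts only on the allylic alkene, and L-(+)-tartrate should deliver oxygen to the face that gives the (2S,3S)-epoxide, which fixes the later C-8 centre.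

Step 4
Reactants: 6 but-2-yn-1-ol
Product: 8 (2Z)-3-iodobut-2-en-1-ol, via cyclic alkenylalanate 7 (not isolated)
Conditions: NaAlH2(OCH2CH2OMe)2, Et2O, 0 °C to rt; then I2, THF, −78 °C to 0 °C
Reagents that add atoms: iodine II
Why: Hydroxyl-directed trans-hydroalumination places aluminium on C-3 in a five-membered alkoxyalanate, and iodinolysis with retention gives the (Z)-iodoalkene.

Step 5
Reactants: 8 (2Z)-3-iodobut-2-en-1-ol
Product: 9 TBS ether of 8
Conditions: TBSCl, imidazole, CH2Cl2, 0 °C to rt
Reagents that add atoms: tert-butyl(chloro)dimethylsilane CC(C)(C)[Si](C)(C)Cl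
Why: Silyl ether formation masks the hydroxyl before the organometallic is made.

Step 6
Reactants: 9 TBS ether of 8 (2.5 equiv); 5 (2S,3S)-epoxy alcohol
Product: 11 (2R,3S)-2-alkenyl-1,3-diol, via alkenylmagnesium chloride 10 (not isolated)
Conditions: iPrMgCl·LiCl, THF, 0 °C to rt; then CuI (10 mol %), 5, −30 °C to 0 °C; aq. NH4Cl
Reagents that add atoms: none
Why: Iodine–magnesium exchange keeps the alkene geometry, and the copper-catalysed SN2 opening of the 2,3-epoxy alcohol at C-2 (anti) installs the (Z)-alkenyl group with inversion, which sets C-8a while C-8 is untouched; the first equivalent of 10 serves as base for the hydroxyl.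

Step 7
Reactants: 11 (2R,3S)-2-alkenyl-1,3-diol
Product: 12 primary TBDPS ether
Conditions: TBDPSCl (1.05 equiv), imidazole, CH2Cl2, 0 °C
Reagents that add atoms: tert-butyl(chloro)diphenylsilane CC(C)(C)[Si](Cl)(c1ccccc1)c1ccccc1
Why: Selective silylation: the bulky chlorosilane should react at the primary hydroxyl much faster than at the secondary one.

Step 8
Reactants: 12 primary TBDPS ether
Product: 13 C-8 benzoate
Conditions: BzCl, pyridine, DMAP (5 mol %), CH2Cl2, 0 °C to rt
Reagents that add atoms: benzoyl chloride O=C(Cl)c1ccccc1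
Why: DMAP-catalysed acylation of the remaining secondary alcohol installs the C-8 benzoate of the target early, where it also serves as protecting group.

Step 9
Reactants: 13 C-8 benzoate
Product: 14 (Z)-allylic alcohol
Conditions: camphorsulfonic acid (10 mol %), MeOH/CH2Cl2, 0 °C
Reagents that add atoms: none
Why: Acid-catalysed methanolysis (selective desilylation) should cleave the primary allylic TBS ether far faster than the TBDPS ether and leave the benzoate.

Step 10
Reactants: 14 (Z)-allylic alcohol
Product: 16 (Z)-allyl pinacol boronate, via allylboronic acid 15 (not isolated)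
Conditions: B2(OH)4, [Pd(MeCN)4](BF4)2 (2 mol %), DMSO/MeOH, rt; then pinacol, MgSO4
Reagents that add atoms: tetrahydroxydiboron OB(O)B(O)O; pinacol CC(C)(O)C(C)(C)O
Why: Palladium-catalysed borylation of a primary allylic alcohol with tetrahydroxydiboron gives the linear allylboronic acid with retention of the (Z)-trisubstituted alkene, and esterification with pinacol makes it a storable reagent.

Step 11
Reactants: 16 (Z)-allyl pinacol boronate; 17 prop-2-enal
Product: 20 cycloheptenol, via triene borate 18 (not isolated), via cycloheptene borate 19 (not isolated)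
Conditions: 17 (1.5 equiv), (S)-TRIP (5 mol %), 4 Å MS, toluene, −30 °C to rt; then dilution with toluene (0.005 M), second-generation Grubbs catalyst (5 mol %), 60 °C; aq. NaHCO3 work-up
Reagents that add atoms: none
Why: The chiral phosphoric acid activates the pinacol boronate, and the (Z)-γ,γ-disubstituted allyl unit of 16 is transferred to acrolein through a closed six-membered chair transition state (Brønsted acid-catalysed carbonyl allylboration, known for allyl, crotyl and γ,γ-disubstituted pinacol allylboronates), which forms the C-3a–C-4 bond and leaves a vinyl group on C-3a; without isolation the new C-5 vinyl group and the C-6 isopropenyl group then undergo ring-closing metathesis (diene metathesis to a trisubstituted cycloalkene, loss of ethene), which forms C-5=C-6. The only ring closed is the seven-membered carbocycle, closed by alkene metathesis between a monosubstituted and a 1,1-disubstituted alkene. C-4 is set relative to C-3a by the chair, in which the vinyl group of acrolein is equatorial and the (Z)-alkene puts C-8a axial, so that O-4 ends syn to C-8a and anti to the methyl group; the absolute sense at both centres is set by the catalyst ((S)-TRIP is expected to direct attack on the Si face of acrolein), which has to overrule the bias of the C-8a centre. The step needs this face selectivity and the seven- over the six-membered metathesis mode (C-3 vinyl with C-6 isopropenyl); the first rests on catalyst control, the second on the C-3 vinyl group being neopentylic on the quaternary C-3a and therefore slow to take up ruthenium, while the C-5 vinyl group with its allylic oxygen initiates first and can only reach C-6.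

Step 12
Reactants: 20 cycloheptenol
Product: 21 C-4 angelate
Conditions: angelic acid, 2,4,6-trichlorobenzoyl chloride, Et3N, toluene, rt; then 20, toluene, 80 °C
Reagents that add atoms: angelic acid C/C=C(/C)C(=O)O
Why: Yamaguchi esterification through the mixed anhydride should acylate the hindered neopentylic C-4 alcohol without isomerising the angelate to the tiglate.

Step 13
Reactants: 21 C-4 angelate
Product: 22 primary alcohol
Conditions: HF·pyridine, pyridine/THF, 0 °C to rt
Reagents that add atoms: none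
Why: Fluoride cleavage of the silyl ether under buffered conditions should free the primary alcohol without acyl migration or ester loss.

Step 14
Reactants: 22 primary alcohol
Product: 23 aldehyde
Conditions: Dess–Martin periodinane, CH2Cl2, 0 °C to rt
Reagents that add atoms: none
Why: Dess–Martin oxidation gives the α-branched aldehyde under near-neutral conditions that should avoid epimerisation at C-8a and β-elimination of benzoate.

Step 15
Reactants: 23 aldehyde
Product: 24 hydroazulenone
Conditions: [Rh(nbd)(dppe)]BF4 (5 mol %, pre-hydrogenated), CH2Cl2, rt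
Reagents that add atoms: none
Why: Rhodium-catalysed intramolecular alkene hydroacylation of the 4-pentenal unit (C-1 aldehyde, vinyl group on the quaternary C-3a) forms the C-1–C-2 bond and the cyclopentanone; no new stereocentre arises and the trans ring fusion follows from the fixed C-3a and C-8a centres.

Step 16
Reactants: 24 hydroazulenone
Product: 25 target CNP0397959.1
Conditions: iPrMgCl, CeCl3 (anhydrous), THF, −78 °C; AcOH quench at −78 °C
Reagents that add atoms: isopropylmagnesium chloride CC(C)[Mg]Cl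
Why: Organocerium 1,2-addition to the enolisable cyclopentanone should outrun ester attack, enolisation and β-hydride reduction, and the nucleophile should enter anti to the angular C-3a methyl group (syn to H-8a), which gives the (1R)-carbinol.

**Compound list**

1 | prop-2-yn-1-ol | C#CCO | starting material
2 | 3-chloro-2-methylprop-1-ene | CC(=C)CCl | starting material
3 | 5-methylhex-5-en-2-yn-1-ol | CC(=C)CC#CCO | intermediate
4 | (2E)-5-methylhexa-2,5-dien-1-ol | CC(=C)C/C=C/CO | intermediate
5 | [(2S,3S)-3-(2-methylprop-2-en-1-yl)oxiran-2-yl]methanol | OC[C@@H]1O[C@H]1CC(C)=C | intermediate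
6 | but-2-yn-1-ol | CC#CCO | starting material
7 | sodium 2,2-bis(2-methoxyethoxy)-3-methyl-2,5-dihydro-1,2-oxaalumol-2-uide | CC1=CCO[Al-]1(OCCOC)OCCOC.[Na+] | intermediate
8 | (2Z)-3-iodobut-2-en-1-ol | C/C(I)=C/CO | intermediate
9 | tert-butyl{[(2Z)-3-iodobut-2-en-1-yl]oxy}dimethylsilane | C/C(I)=C/CO[Si](C)(C)C(C)(C)C | intermediate
10 | [(2Z)-4-{[tert-butyl(dimethyl)silyl]oxy}but-2-en-2-yl]magnesium chloride | C/C([Mg]Cl)=C/CO[Si](C)(C)C(C)(C)C | intermediate
11 | (2R,3S)-2-[(2Z)-4-{[tert-butyl(dimethyl)silyl]oxy}but-2-en-2-yl]-5-methylhex-5-ene-1,3-diol | C=C(C)C[C@H](O)[C@@H](CO)/C(C)=C\CO[Si](C)(C)C(C)(C)C | intermediate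
12 | (2R,3S)-2-[(2Z)-4-{[tert-butyl(dimethyl)silyl]oxy}but-2-en-2-yl]-1-{[tert-butyl(diphenyl)silyl]oxy}-5-methylhex-5-en-3-ol | C=C(C)C[C@H](O)[C@@H](CO[Si](c1ccccc1)(c1ccccc1)C(C)(C)C)/C(C)=C\CO[Si](C)(C)C(C)(C)C | intermediate
13 | (2R,3S)-2-[(2Z)-4-{[tert-butyl(dimethyl)silyl]oxy}but-2-en-2-yl]-1-{[tert-butyl(diphenyl)silyl]oxy}-5-methylhex-5-en-3-yl benzoate | C=C(C)C[C@H](OC(=O)c1ccccc1)[C@@H](CO[Si](c1ccccc1)(c1ccccc1)C(C)(C)C)/C(C)=C\CO[Si](C)(C)C(C)(C)C | intermediate
14 | (2R,3S)-1-{[tert-butyl(diphenyl)silyl]oxy}-2-[(2Z)-4-hydroxybut-2-en-2-yl]-5-methylhex-5-en-3-yl benzoate | C=C(C)C[C@H](OC(=O)c1ccccc1)[C@@H](CO[Si](c1ccccc1)(c1ccccc1)C(C)(C)C)/C(C)=C\CO | intermediate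
15 | {(2Z)-3-[(2R,3S)-3-(benzoyloxy)-1-{[tert-butyl(diphenyl)silyl]oxy}-5-methylhex-5-en-2-yl]but-2-en-1-yl}boronic acid | C=C(C)C[C@H](OC(=O)c1ccccc1)[C@@H](CO[Si](c1ccccc1)(c1ccccc1)C(C)(C)C)/C(C)=C\CB(O)O | intermediate
16 | (2R,3S)-1-{[tert-butyl(diphenyl)silyl]oxy}-5-methyl-2-[(2Z)-4-(4,4,5,5-tetramethyl-1,3,2-dioxaborolan-2-yl)but-2-en-2-yl]hex-5-en-3-yl benzoate | C=C(C)C[C@H](OC(=O)c1ccccc1)[C@@H](CO[Si](c1ccccc1)(c1ccccc1)C(C)(C)C)/C(C)=C\CB1OC(C)(C)C(C)(C)O1 | intermediate
17 | prop-2-enal (acrolein) | C=CC=O | starting material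
18 | (3R,4S,5R,6S)-5-({[tert-butyl(diphenyl)silyl]oxy}methyl)-4-ethenyl-4,8-dimethyl-3-[(4,4,5,5-tetramethyl-1,3,2-dioxaborolan-2-yl)oxy]nona-1,8-dien-6-yl benzoate | C=C(C)C[C@H](OC(=O)c1ccccc1)[C@@H](CO[Si](c1ccccc1)(c1ccccc1)C(C)(C)C)[C@](C)(C=C)[C@H](OB1OC(C)(C)C(C)(C)O1)C=C | intermediate
19 | (1S,2R,3S,4R)-2-({[tert-butyl(diphenyl)silyl]oxy}methyl)-3-ethenyl-3,6-dimethyl-4-[(4,4,5,5-tetramethyl-1,3,2-dioxaborolan-2-yl)oxy]cyclohept-5-en-1-yl benzoate | CC1=C[C@@H](OB2OC(C)(C)C(C)(C)O2)[C@@](C)(C=C)[C@H](CO[Si](c2ccccc2)(c2ccccc2)C(C)(C)C)[C@@H](OC(=O)c2ccccc2)C1 | intermediate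
20 | (1S,2R,3S,4R)-2-({[tert-butyl(diphenyl)silyl]oxy}methyl)-3-ethenyl-4-hydroxy-3,6-dimethylcyclohept-5-en-1-yl benzoate | CC1=C[C@@H](O)[C@@](C)(C=C)[C@H](CO[Si](c2ccccc2)(c2ccccc2)C(C)(C)C)[C@@H](OC(=O)c2ccccc2)C1 | intermediate
21 | (1S,2R,3S,4R)-2-({[tert-butyl(diphenyl)silyl]oxy}methyl)-3-ethenyl-3,6-dimethyl-4-{[(2Z)-2-methylbut-2-enoyl]oxy}cyclohept-5-en-1-yl benzoate | C/C=C(/C)C(=O)O[C@@H]1C=C(C)C[C@H](OC(=O)c2ccccc2)[C@@H](CO[Si](c2ccccc2)(c2ccccc2)C(C)(C)C)[C@]1(C)C=C | intermediate
22 | (1S,2R,3S,4R)-3-ethenyl-2-(hydroxymethyl)-3,6-dimethyl-4-{[(2Z)-2-methylbut-2-enoyl]oxy}cyclohept-5-en-1-yl benzoate | C/C=C(/C)C(=O)O[C@@H]1C=C(C)C[C@H](OC(=O)c2ccccc2)[C@@H](CO)[C@]1(C)C=C | intermediate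
23 | (1S,2S,3S,4R)-3-ethenyl-2-formyl-3,6-dimethyl-4-{[(2Z)-2-methylbut-2-enoyl]oxy}cyclohept-5-en-1-yl benzoate | C/C=C(/C)C(=O)O[C@@H]1C=C(C)C[C@H](OC(=O)c2ccccc2)[C@@H](C=O)[C@]1(C)C=C | intermediate
24 | (3aS,4R,8S,8aS)-3a,6-dimethyl-4-{[(2Z)-2-methylbut-2-enoyl]oxy}-1-oxo-1,2,3,3a,4,7,8,8a-octahydroazulen-8-yl benzoate | C/C=C(/C)C(=O)O[C@@H]1C=C(C)C[C@H](OC(=O)c2ccccc2)[C@@H]2[C@]1(C)CCC2=O | intermediate
25 | (1R,3aS,4R,8S,8aS)-1-hydroxy-3a,6-dimethyl-4-{[(2Z)-2-methylbut-2-enoyl]oxy}-1-(propan-2-yl)-1,2,3,3a,4,7,8,8a-octahydroazulen-8-yl benzoate | C/C=C(/C)C(=O)O[C@@H]1C=C(C)C[C@H](OC(=O)c2ccccc2)[C@@H]2[C@]1(C)CC[C@@]2(O)C(C)C | target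

**Step count and risks**

Total step count: 16. Longest linear sequence: 14 steps (steps 1–3 and 6–16).

Steps most likely to fail:

1. Step 11. The risk is poor face selectivity in the allyl transfer, because the acid catalyst must overrule the allylic-strain preference of the C-8a centre (a mismatched pair), and leakage into the six-membered metathesis mode. Fallback from 14 to 20: N-chlorosuccinimide and Me2S convert the allylic alcohol into the (Z)-allylic chloride F1 with retention of geometry. HSiCl3, CuCl and iPr2NEt then give the (Z)-allyltrichlorosilane F2. Lewis-base-catalysed allylation of acrolein 17 with a chiral bisphosphoramide proceeds through a closed chair at hexacoordinate silicon and is stereospecific; this reaction type is known to build quaternary centres from γ,γ-disubstituted allyltrichlorosilanes under strong catalyst control. It gives the triene alcohol F3, which is isolated and closed in a separate ring-closing metathesis with second-generation Hoveyda–Grubbs catalyst to 20.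

2. Step 6. The risk is attack of the hindered α-branched alkenyl group at C-3 instead of C-2 of the epoxy alcohol, or slow transfer of that group. Fallback from 5 to 11: TEMPO and PhI(OAc)2 in aqueous MeCN oxidise the epoxy alcohol to the epoxy acid F4. The lithium dialkenylcuprate made from 9 (tBuLi, then CuI) opens the carboxylate-bearing epoxide at the α-carbon, which is the inherent site for cuprates on 2,3-epoxy acids, and gives the β-hydroxy acid F5. LiAlH4 reduction of the acid returns diol 11.

3. Step 16. The risk is reduction of the hindered ketone by β-hydride transfer from the branched nucleophile, enolisation followed by β-elimination of benzoate, or attack on the esters. Fallback from 24 to 25: isopropenylmagnesium bromide with CeCl3, which has no β-hydrogen to deliver, gives the isopropenyl carbinol F6. Hydrogenation with RhCl(PPh3)3 under H2 should reduce only the 1,1-disubstituted alkene and give 25.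

**Further compounds**

F1 | step 11 | (2R,3S)-1-{[tert-butyl(diphenyl)silyl]oxy}-2-[(2Z)-4-chlorobut-2-en-2-yl]-5-methylhex-5-en-3-yl benzoate | C=C(C)C[C@H](OC(=O)c1ccccc1)[C@@H](CO[Si](c1ccccc1)(c1ccccc1)C(C)(C)C)/C(C)=C\CCl
F2 | step 11 | (2R,3S)-1-{[tert-butyl(diphenyl)silyl]oxy}-5-methyl-2-[(2Z)-4-(trichlorosilyl)but-2-en-2-yl]hex-5-en-3-yl benzoate | C=C(C)C[C@H](OC(=O)c1ccccc1)[C@@H](CO[Si](c1ccccc1)(c1ccccc1)C(C)(C)C)/C(C)=C\C[Si](Cl)(Cl)Cl
F3 | step 11 | (3R,4S,5R,6S)-5-({[tert-butyl(diphenyl)silyl]oxy}methyl)-4-ethenyl-3-hydroxy-4,8-dimethylnona-1,8-dien-6-yl benzoate | C=C(C)C[C@H](OC(=O)c1ccccc1)[C@@H](CO[Si](c1ccccc1)(c1ccccc1)C(C)(C)C)[C@](C)(C=C)[C@H](O)C=C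
F4 | step 6 | (2R,3S)-3-(2-methylprop-2-en-1-yl)oxirane-2-carboxylic acid | OC(=O)[C@@H]1O[C@H]1CC(C)=C
F5 | step 6 | (2S,3S)-2-[(2Z)-4-{[tert-butyl(dimethyl)silyl]oxy}but-2-en-2-yl]-3-hydroxy-5-methylhex-5-enoic acid | C=C(C)C[C@H](O)[C@@H](C(=O)O)/C(C)=C\CO[Si](C)(C)C(C)(C)C
F6 | step 16 | (1S,3aS,4R,8S,8aS)-1-hydroxy-3a,6-dimethyl-4-{[(2Z)-2-methylbut-2-enoyl]oxy}-1-(prop-1-en-2-yl)-1,2,3,3a,4,7,8,8a-octahydroazulen-8-yl benzoate | C/C=C(/C)C(=O)O[C@@H]1C=C(C)C[C@H](OC(=O)c2ccccc2)[C@@H]2[C@]1(C)CC[C@@]2(O)C(C)=C
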